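**Plan**
Cuts: in each indole the N1–C2 and C3–C3a bonds of the pyrrole ring (four bonds, two rings), then the two C(sp2)–C(sp) bonds at imidazole C2 and C4.
Enabling feature: both indoles are attached through C3 to the imidazole (one at C2, one at C4), with H on C2 and Br on C6, para to C3a. Each pyrrole ring therefore equals 5-bromo-2-iodoaniline plus an imidazolyl alkyne whose silyl cap stands in for the C2 hydrogen.
Forward: the imidazole ring is bought as its tribromide, then N-SEM protected, alkynylated at C2, freed of the C5 bromine and alkynylated at C4.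
Both pyrrole rings then close in one twofold Larock heteroannulation, and acid removes the two C2 silyl groups and the SEM group.
Stereochemistry: the target is achiral with no stereocentre, so all control is site- and regioselectivity.

Key step: step 5

Assumption: in the twofold annulation the less hindered alkyne at imidazole C4 is taken to react first, and in the final deprotection the C2 silyl groups are taken to leave before the SEM group; neither order affects the product.

**Step 1**
Reactants: 1 2,4,5-tribromo-1H-imidazole; 2 2-(trimethylsilyl)ethoxymethyl chloride (SEMCl)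
Product: 4 2,4,5-tribromo-1-{[2-(trimethylsilyl)ethoxy]methyl}-1H-imidazole, via sodium 2,4,5-tribromoimidazolide 3 (not isolated)
Conditions: NaH (1.1 equiv), THF, 0 °C; then 2 (1.1 equiv), 0 °C to rt
Reagents that add atoms: 2-(trimethylsilyl)ethoxymethyl chloride (2), C[Si](C)(C)CCOCCl
Why: Deprotonation and N-alkylation with a chloromethyl ether (SN2) is the standard way to SEM-protect imidazoles, and because the anion 3 is symmetric only one N-SEM isomer can arise.

**Step 2**
Reactants: 4 2,4,5-tribromo-1-{[2-(trimethylsilyl)ethoxy]methyl}-1H-imidazole; 5 triethylsilylacetylene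
Product: 6 4,5-dibromo-2-[(triethylsilyl)ethynyl]-1-{[2-(trimethylsilyl)ethoxy]methyl}-1H-imidazole
Conditions: 5 (1.05 equiv), PdCl2(PPh3)2 (3 mol %), CuI (5 mol %), Et3N, THF, rt to 50 °C
Reagents that add atoms: triethylsilylacetylene (5), CC[Si](CC)(CC)C#C
Why: Sonogashira coupling: the C2–Br bond lies between both ring nitrogens, is the most electron-poor of the three and is the known first site of palladium cross-coupling in N-protected 2,4,5-tribromoimidazoles, so with the alkyne as limiting partner a single alkynylation at C2 should result.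

**Step 3**
Reactants: 6 4,5-dibromo-2-[(triethylsilyl)ethynyl]-1-{[2-(trimethylsilyl)ethoxy]methyl}-1H-imidazole
Product: 8 4-bromo-2-[(triethylsilyl)ethynyl]-1-{[2-(trimethylsilyl)ethoxy]methyl}-1H-imidazole, via C5-lithio imidazole 7 (not isolated)
Conditions: n-BuLi (1.05 equiv), THF, −78 °C; then MeOH, −78 °C to rt
Reagents that add atoms: none
Why: Bromine–lithium exchange of N-protected 4,5-dibromoimidazoles is known to take place at C5, where the carbanion sits next to N1 and can be held by the SEM oxygen, and at −78 °C it outruns any attack on the silyl alkyne or on C4–Br, so that protonation leaves the 4-bromide alone.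

**Step 4**
Reactants: 8 4-bromo-2-[(triethylsilyl)ethynyl]-1-{[2-(trimethylsilyl)ethoxy]methyl}-1H-imidazole; 5 triethylsilylacetylene
Product: 9 2,4-bis[(triethylsilyl)ethynyl]-1-{[2-(trimethylsilyl)ethoxy]methyl}-1H-imidazole
Conditions: 5 (1.5 equiv), PdCl2(PhCN)2 (5 mol %), [HP(t-Bu)3]BF4 (10 mol %), CuI (5 mol %), i-Pr2NH, dioxane, 60 °C
Reagents that add atoms: triethylsilylacetylene (5), CC[Si](CC)(CC)C#C
Why: Sonogashira coupling at the only C–Br bond left, which is the least reactive one of the imidazole and is therefore addressed with the electron-rich, bulky P(t-Bu)3 ligand known to bring unactivated aryl and heteroaryl bromides into this reaction under mild heating that the triethylsilyl caps tolerate.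

**Step 5**
Reactants: 9 2,4-bis[(triethylsilyl)ethynyl]-1-{[2-(trimethylsilyl)ethoxy]methyl}-1H-imidazole; 10 5-bromo-2-iodoaniline
Product: 12 2,4-bis[6-bromo-2-(triethylsilyl)-1H-indol-3-yl]-1-{[2-(trimethylsilyl)ethoxy]methyl}-1H-imidazole, via C4 mono-indole 11 (not isolated)
Conditions: 10 (2.4 equiv), Pd(OAc)2 (10 mol %), LiCl (2 equiv), Na2CO3 (6 equiv), DMF, 100 °C
Reagents that add atoms: 5-bromo-2-iodoaniline (10), Nc1cc(Br)ccc1I
Why: Pd(OAc)2 is reduced in the flask to zerovalent palladium, which adds to the C–I bond of 10; the chloride-bound arylpalladium species then adds syn across one alkyne of 9, placing the aryl carbon (future C3a) on the imidazole-bearing carbon (future C3) and palladium on the silyl-bearing carbon (future C2). The neighbouring NH2 group replaces halide on palladium, base takes up HI, and C–N reductive elimination from the six-membered azapalladacycle forms N1–C2, so each pyrrole ring closes as a formal [3+2] annulation (C3a–C7a–N1 from the aniline, C2–C3 from the alkyne); the cycle then repeats on the alkyne left in 11. This is the Larock heteroannulation, whose closest known case is the reaction of ortho-iodoanilines with aryl(trialkylsilyl)alkynes to give 3-aryl-2-silylindoles, used here twice on one substrate. Regiochemistry rests on the triethylsilyl group, the bulkier alkyne terminus, which ends next to palladium and later next to nitrogen and so puts the imidazole on C3 at both sites. Chemoselectivity rests on the much faster oxidative addition of C–I than of C–Br at a phosphine-free catalyst at 100 °C or below, helped by a slight excess of 10 so that an iodide is always on offer. No stereocentre is formed, the SEM group keeps the imidazole N–H away from palladium and base, and early loss of a C2 silyl group from a finished indole is harmless because step 6 removes it anyway.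

**Step 6**
Reactants: 12 2,4-bis[6-bromo-2-(triethylsilyl)-1H-indol-3-yl]-1-{[2-(trimethylsilyl)ethoxy]methyl}-1H-imidazole
Product: 14 nortopsentin A [2,4-bis(6-bromo-1H-indol-3-yl)-1H-imidazole], via N-SEM bis-indole 13 (not isolated)
Conditions: 6 M aq HCl, EtOH, 80 °C
Reagents that add atoms: none
Why: Acid-mediated ipso-protodesilylation of 2-silylindoles and acid hydrolysis of the N,O-acetal of an N-SEM imidazole are both standard deprotections, the protonated imidazole shields the indoles from acid-induced self-condensation, and the aryl bromides are inert to hot aqueous HCl.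

**Compound list**
1 | 2,4,5-tribromo-1H-imidazole | Brc1nc(Br)c(Br)[nH]1 | starting material
2 | 2-(trimethylsilyl)ethoxymethyl chloride | C[Si](C)(C)CCOCCl | starting material
3 | sodium 2,4,5-tribromoimidazolide | [Na+].Brc1nc(Br)c(Br)[n-]1 | intermediate
4 | 2,4,5-tribromo-1-{[2-(trimethylsilyl)ethoxy]methyl}-1H-imidazole | Brc1nc(Br)c(Br)n1COCC[Si](C)(C)C | intermediate
5 | triethylsilylacetylene | CC[Si](CC)(CC)C#C | starting material
6 | 4,5-dibromo-2-[(triethylsilyl)ethynyl]-1-{[2-(trimethylsilyl)ethoxy]methyl}-1H-imidazole | CC[Si](CC)(CC)C#Cc1nc(Br)c(Br)n1COCC[Si](C)(C)C | intermediate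
7 | 4-bromo-5-lithio-2-[(triethylsilyl)ethynyl]-1-{[2-(trimethylsilyl)ethoxy]methyl}-1H-imidazole | CC[Si](CC)(CC)C#Cc1nc(Br)c([Li])n1COCC[Si](C)(C)C | intermediate
8 | 4-bromo-2-[(triethylsilyl)ethynyl]-1-{[2-(trimethylsilyl)ethoxy]methyl}-1H-imidazole | CC[Si](CC)(CC)C#Cc1nc(Br)cn1COCC[Si](C)(C)C | intermediate
9 | 2,4-bis[(triethylsilyl)ethynyl]-1-{[2-(trimethylsilyl)ethoxy]methyl}-1H-imidazole | CC[Si](CC)(CC)C#Cc1cn(COCC[Si](C)(C)C)c(C#C[Si](CC)(CC)CC)n1 | intermediate
10 | 5-bromo-2-iodoaniline | Nc1cc(Br)ccc1I | starting material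
11 | 4-[6-bromo-2-(triethylsilyl)-1H-indol-3-yl]-2-[(triethylsilyl)ethynyl]-1-{[2-(trimethylsilyl)ethoxy]methyl}-1H-imidazole | CC[Si](CC)(CC)C#Cc1nc(-c2c([Si](CC)(CC)CC)[nH]c3cc(Br)ccc23)cn1COCC[Si](C)(C)C | intermediate
12 | 2,4-bis[6-bromo-2-(triethylsilyl)-1H-indol-3-yl]-1-{[2-(trimethylsilyl)ethoxy]methyl}-1H-imidazole | CC[Si](CC)(CC)c1[nH]c2cc(Br)ccc2c1-c1cn(COCC[Si](C)(C)C)c(-c2c([Si](CC)(CC)CC)[nH]c3cc(Br)ccc23)n1 | intermediate
13 | 2,4-bis(6-bromo-1H-indol-3-yl)-1-{[2-(trimethylsilyl)ethoxy]methyl}-1H-imidazole | Brc1ccc2c(c[nH]c2c1)-c1cn(COCC[Si](C)(C)C)c(-c2c[nH]c3cc(Br)ccc23)n1 | intermediate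
14 | nortopsentin A, 2,4-bis(6-bromo-1H-indol-3-yl)-1H-imidazole | Brc1ccc2c(-c3c[nH]c(-c4c[nH]c5cc(Br)ccc45)n3)c[nH]c2c1 | target

**Step count**
Total steps: 6. Longest linear sequence: 6 steps (1 → 4 → 6 → 8 → 9 → 12 → 14).

**Steps most likely to fail**

**Step 5.**
- What may go wrong: two consecutive annulations need long heating. During it, zerovalent palladium may begin to insert into C–Br bonds and cause oligomerisation. The sequence may stall after the first ring closure at the alkyne flanked by the SEM group. The basic imidazole nitrogen may also tie up the catalyst.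
- Fallback: ring construction on the imidazole is given up, and preformed 6-bromoindoles are joined to the same halogenated core by Suzuki–Miyaura coupling. It sets out from 4 and comes back at 14.
- Commercial tert-butyl 6-bromoindole-1-carboxylate is borylated at C3 ([Ir(OMe)(cod)]2, dtbpy, B2pin2, THF, 60 °C) to tert-butyl 6-bromo-3-(4,4,5,5-tetramethyl-1,3,2-dioxaborolan-2-yl)indole-1-carboxylate F1.
- Coupling of F1 with 4 (Pd(PPh3)4, K3PO4, dioxane/H2O, 70 °C) should occur at the most reactive C2–Br bond. It should give tert-butyl 6-bromo-3-(4,5-dibromo-1-SEM-imidazol-2-yl)indole-1-carboxylate F2.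
- i-PrMgCl·LiCl (THF, −40 °C) exchanges only the activated C5 bromine, giving the C5-chloromagnesio imidazole F3. MeOH protonates it to tert-butyl 6-bromo-3-(4-bromo-1-SEM-imidazol-2-yl)indole-1-carboxylate F4.
- A second coupling with F1 uses the C4–Br bond, which lies next to the imine-type nitrogen and is expected to react ahead of the electron-rich indolyl bromides. It gives 1-SEM-2,4-bis(6-bromo-1-Boc-indol-3-yl)imidazole F5.
- The conditions of step 6 then remove both Boc groups and the SEM group to give 14.

**Step 4.**
- What may go wrong: oxidative addition into the C4–Br bond may be sluggish, so oxidative homocoupling of the alkyne and slow desilylation could take over on extended heating.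
- Fallback: the leaving group is changed before coupling. It sets out from 8 and comes back at 9.
- A copper-catalysed aromatic Finkelstein exchange (CuI, trans-N,N'-dimethylcyclohexane-1,2-diamine, NaI, dioxane, 110 °C) turns 8 into 4-iodo-2-[(triethylsilyl)ethynyl]-1-SEM-imidazole F6.
- The C–I bond of F6 should undergo Sonogashira coupling with 5 at room temperature (PdCl2(PPh3)2, CuI, Et3N, THF) to give 9.

**Step 2.**
- What may go wrong: site selectivity may erode, because the first alkynyl group makes the ring more electron-poor and invites a second alkynylation at C5.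
- Fallback: the three positions are differentiated by halogen identity rather than by rate. It sets out from 4 and comes back at 6.
- Bromine–lithium exchange on N-protected 2,4,5-tribromoimidazoles occurs first at C2, so n-BuLi (1.0 equiv, THF, −78 °C) gives the 4,5-dibromo-2-lithio-1-SEM-imidazole F7.
- Iodine converts F7 into 4,5-dibromo-2-iodo-1-SEM-imidazole F8.
- Sonogashira coupling of F8 with 5 at room temperature (PdCl2(PPh3)2, CuI, Et3N, THF) should touch only the C–I bond and deliver 6.

**Further compounds**
F1 | step 5 | tert-butyl 6-bromo-3-(4,4,5,5-tetramethyl-1,3,2-dioxaborolan-2-yl)indole-1-carboxylate | CC(C)(C)OC(=O)n1cc(B2OC(C)(C)C(C)(C)O2)c2ccc(Br)cc21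
F2 | step 5 | tert-butyl 6-bromo-3-(4,5-dibromo-1-{[2-(trimethylsilyl)ethoxy]methyl}imidazol-2-yl)indole-1-carboxylate | CC(C)(C)OC(=O)n1cc(-c2nc(Br)c(Br)n2COCC[Si](C)(C)C)c2ccc(Br)cc21
F3 | step 5 | tert-butyl 6-bromo-3-(4-bromo-5-chloromagnesio-1-{[2-(trimethylsilyl)ethoxy]methyl}imidazol-2-yl)indole-1-carboxylate | CC(C)(C)OC(=O)n1cc(-c2nc(Br)c([Mg]Cl)n2COCC[Si](C)(C)C)c2ccc(Br)cc21
F4 | step 5 | tert-butyl 6-bromo-3-(4-bromo-1-{[2-(trimethylsilyl)ethoxy]methyl}imidazol-2-yl)indole-1-carboxylate | CC(C)(C)OC(=O)n1cc(-c2nc(Br)cn2COCC[Si](C)(C)C)c2ccc(Br)cc21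
F5 | step 5 | 2,4-bis[6-bromo-1-(tert-butoxycarbonyl)indol-3-yl]-1-{[2-(trimethylsilyl)ethoxy]methyl}imidazole | CC(C)(C)OC(=O)n1cc(-c2cn(COCC[Si](C)(C)C)c(-c3cn(C(=O)OC(C)(C)C)c4cc(Br)ccc34)n2)c2ccc(Br)cc21
F6 | step 4 | 4-iodo-2-[(triethylsilyl)ethynyl]-1-{[2-(trimethylsilyl)ethoxy]methyl}imidazole | CC[Si](CC)(CC)C#Cc1nc(I)cn1COCC[Si](C)(C)C
F7 | step 2 | 4,5-dibromo-2-lithio-1-{[2-(trimethylsilyl)ethoxy]methyl}imidazole | [Li]c1nc(Br)c(Br)n1COCC[Si](C)(C)C
F8 | step 2 | 4,5-dibromo-2-iodo-1-{[2-(trimethylsilyl)ethoxy]methyl}imidazole | Ic1nc(Br)c(Br)n1COCC[Si](C)(C)C
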